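The pyran ring C of the upper epicatechin gallate unit is built last, from an acyclic precursor. The route exploits that its C4 is an aldehyde-level carbon bonded to two phloroglucinol rings, C4a of its own ring A and C8 of the middle unit. In one Lewis-acid operation the diethyl acetal carbon of a chiral aryl ether (C2 and C3 preset, ring A attached only through O1) is attacked by ring A, whose two ortho carbons are equivalent, closing ring C; the resulting 4-ethoxyflavan ionises and its C4 cation is captured by C8 of a preformed epigallocatechin gallate–catechin gallate dimer, setting the 4β bond. Global hydrogenolysis ends the synthesis.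

Key step: step 12

Remark: the target is read as (−)-epicatechin 3-O-gallate-(4β→8)-(−)-epigallocatechin 3-O-gallate-(4β→8)-(+)-catechin 3-O-gallate (upper and middle units 2R,3R with 3,4-trans interflavan bonds, lower unit 2R,3S); compounds 1, 2, 6, 8, 10 and 13 are taken as purchasable.

Step 1
Reactants: 1 4-bromo-1,2-bis(benzyloxy)benzene; 2 3,3-diethoxyprop-1-yne
Product: 3 1,2-bis(benzyloxy)-4-(3,3-diethoxyprop-1-yn-1-yl)benzene
Conditions: PdCl2(MeCN)2 (2 mol %), XPhos (6 mol %), Cs2CO3, MeCN, 80 °C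
Reagents that add atoms: none
Why: Copper-free Sonogashira coupling of an electron-rich aryl bromide with a terminal alkyne under a bulky biarylphosphine–palladium catalyst; the acetal is inert to the basic medium and no stereocentre is formed.

Step 2
Reactants: 3 1,2-bis(benzyloxy)-4-(3,3-diethoxyprop-1-yn-1-yl)benzene
Product: 4 1,2-bis(benzyloxy)-4-[(Z)-3,3-diethoxyprop-1-en-1-yl]benzene
Conditions: H2 (1 atm), 5% Pd/CaCO3 poisoned with Pb(OAc)2, quinoline, EtOAc, rt
Reagents that add atoms: none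
Why: Lindlar semihydrogenation delivers both hydrogens to one face of the aryl alkyne and should give the (Z)-alkene, while benzyl ethers and the acetal are untouched by the poisoned catalyst.

Step 3
Reactants: 4 1,2-bis(benzyloxy)-4-[(Z)-3,3-diethoxyprop-1-en-1-yl]benzene
Product: 5 (2S,3S)-2-[3,4-bis(benzyloxy)phenyl]-3-(diethoxymethyl)oxirane (cis-epoxide)
Conditions: (S,S)-N,N'-bis(3,5-di-tert-butylsalicylidene)-1,2-cyclohexanediaminomanganese chloride (5 mol %), 4-phenylpyridine N-oxide (25 mol %), aq NaOCl buffered to pH 11.3, CH2Cl2, 0 °C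
Reagents that add atoms: sodium hypochlorite, [Na+].[O-]Cl
Why: Jacobsen–Katsuki epoxidation, for which cis-disubstituted aryl-conjugated alkenes are the best substrate class; the chiral salen ligand on the manganese oxo species selects the alkene face, so both stereocentres (C2 and C3 of the future flavan) are set under catalyst control, the (S,S) ligand being chosen by analogy with (Z)-cinnamate esters, and the basic buffer protects the acid-labile epoxide.

Step 4
Reactants: 5 (2S,3S)-2-[3,4-bis(benzyloxy)phenyl]-3-(diethoxymethyl)oxirane; 6 3,5-bis(benzyloxy)phenol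
Product: 7 (1R,2S)-1-[3,4-bis(benzyloxy)phenyl]-1-[3,5-bis(benzyloxy)phenoxy]-3,3-diethoxypropan-2-ol
Conditions: 6 (1.5 equiv), Cs2CO3 (0.3 equiv), DMF, 70 °C
Reagents that add atoms: none
Why: Base-mediated SN2 opening of the epoxide by the phenoxide at the benzylic carbon (activated by the dialkoxyphenyl group, while the other carbon is deactivated and shielded by the acetal) with inversion should turn the cis-epoxide into the threo aryl ether, which is the future 2R centre with O1 in place and the 3-hydroxyl retained.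

Step 5
Reactants: 7 (1R,2S)-1-[3,4-bis(benzyloxy)phenyl]-1-[3,5-bis(benzyloxy)phenoxy]-3,3-diethoxypropan-2-ol; 8 3,4,5-tris(benzyloxy)benzoic acid
Product: 9 (1R,2S)-1-[3,4-bis(benzyloxy)phenyl]-1-[3,5-bis(benzyloxy)phenoxy]-3,3-diethoxypropan-2-yl 3,4,5-tris(benzyloxy)benzoate
Conditions: 8 (1.5 equiv), DCC, DMAP (0.3 equiv), CH2Cl2, 0 °C to rt
Reagents that add atoms: none
Why: Steglich esterification acylates the only free hydroxyl without touching either stereocentre, the acetal or the benzylic aryl ether.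

Step 6
Reactants: 10 (+)-catechin
Product: 11 5,7,3',4'-tetra-O-benzyl-(+)-catechin, (2R,3S)-5,7-bis(benzyloxy)-2-[3,4-bis(benzyloxy)phenyl]chroman-3-ol
Conditions: BnBr (4.4 equiv), K2CO3, DMF, −10 °C to rt, argon
Reagents that add atoms: benzyl bromide, BrCc1ccccc1
Why: Williamson etherification of the four phenols, which are far more acidic than the 3-hydroxyl; low temperature and exclusion of air limit C-benzylation and base-induced epimerisation at C2, and both stereocentres come unchanged from the natural product.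

Step 7
Reactants: 11 5,7,3',4'-tetra-O-benzyl-(+)-catechin; 8 3,4,5-tris(benzyloxy)benzoic acid
Product: 12 5,7,3',4'-tetra-O-benzyl-(+)-catechin 3-O-[3,4,5-tris(benzyloxy)benzoate]
Conditions: 8 (1.5 equiv), DCC, DMAP, CH2Cl2, rt
Reagents that add atoms: none
Why: Steglich esterification of the secondary 3-hydroxyl, the standard way to galloylate benzylated flavan-3-ols, with no change at C2 or C3.

Step 8
Reactants: 13 (−)-epigallocatechin
Product: 14 5,7,3',4',5'-penta-O-benzyl-(−)-epigallocatechin, (2R,3R)-5,7-bis(benzyloxy)-2-[3,4,5-tris(benzyloxy)phenyl]chroman-3-ol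
Conditions: BnBr (5.5 equiv), K2CO3, DMF, −10 °C to rt, argon
Reagents that add atoms: benzyl bromide, BrCc1ccccc1
Why: Williamson etherification of the five phenols, which carbonate deprotonates while the secondary 3-hydroxyl stays un-ionised; fast alkylation under argon at low temperature should prevent autoxidation of the pyrogallol ring B and epimerisation at C2, and both stereocentres come unchanged from the natural product.

Step 9
Reactants: 14 5,7,3',4',5'-penta-O-benzyl-(−)-epigallocatechin; 8 3,4,5-tris(benzyloxy)benzoic acid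
Product: 15 octa-O-benzyl-(−)-epigallocatechin 3-O-gallate, (2R,3R)-5,7-bis(benzyloxy)-2-[3,4,5-tris(benzyloxy)phenyl]chroman-3-yl 3,4,5-tris(benzyloxy)benzoate
Conditions: 8 (1.5 equiv), DCC, DMAP, CH2Cl2, rt
Reagents that add atoms: none
Why: Steglich esterification of the axial 3-hydroxyl of the 2,3-cis flavan, the only free hydroxyl, installs the protected gallate without touching C2 or C3.

Step 10
Reactants: 15 octa-O-benzyl-(−)-epigallocatechin 3-O-gallate
Product: 16 (2R,3R,4S)-5,7-bis(benzyloxy)-4-(2-ethoxyethoxy)-2-[3,4,5-tris(benzyloxy)phenyl]chroman-3-yl 3,4,5-tris(benzyloxy)benzoate (4β-alkoxy, trans to the 3-ester)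
Conditions: DDQ (2 equiv), 2-ethoxyethanol (5 equiv), CH2Cl2, rt
Reagents that add atoms: 2-ethoxyethanol, CCOCCO
Why: DDQ benzylic oxidation: hydride abstraction from C4–H, activated by the 5,7-dialkoxy ring A, gives the flavan-4-yl cation, which the alcohol should trap trans to the 3-acyloxy group; this is the standard C4 activation of benzylated flavan-3-ols.

Step 11
Reactants: 16 4β-(2-ethoxyethoxy)-octa-O-benzyl-epigallocatechin gallate; 12 5,7,3',4'-tetra-O-benzyl-(+)-catechin 3-O-[3,4,5-tris(benzyloxy)benzoate]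
Product: 17 pentadeca-O-benzyl ether of (−)-epigallocatechin 3-O-gallate-(4β→8)-(+)-catechin 3-O-gallate
Conditions: 12 (3 equiv), TMSOTf (0.1 equiv), CH2Cl2, −78 °C, then Et3N
Reagents that add atoms: none
Why: TMSOTf-promoted Friedel–Crafts condensation of a 4-alkoxyflavan with a flavan-3-ol nucleophile; the cation of the 2,3-cis unit should be attacked by the most nucleophilic free position (C8) of the excess catechin unit on the face anti to the 3-galloyloxy group, setting the 4β (3,4-trans) bond.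

Step 12
Reactants: 9 (1R,2S)-1-[3,4-bis(benzyloxy)phenyl]-1-[3,5-bis(benzyloxy)phenoxy]-3,3-diethoxypropan-2-yl 3,4,5-tris(benzyloxy)benzoate; 17 pentadeca-O-benzyl dimer
Product: 19 docosa-O-benzyl ether of (−)-epicatechin 3-O-gallate-(4β→8)-(−)-epigallocatechin 3-O-gallate-(4β→8)-(+)-catechin 3-O-gallate, via 4-ethoxyflavan gallate 18 (not isolated)
Conditions: 17 (1.5 equiv, excess recovered), TMSOTf (0.3 equiv), 4 Å molecular sieves, CH2Cl2 (0.02 M), −78 to −30 °C, then Et3N
Reagents that add atoms: none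
Why: TMSOTf ionises the acetal of 9 (helped by the neighbouring galloyl carbonyl) to a C4 oxocarbenium ion that the tethered 3,5-bis(benzyloxy)phenyl ether attacks through an ortho carbon, a 6-exo-trig Friedel–Crafts closure that forms C4–C4a and ring C and gives 18; the same acid then removes the second ethoxy group, and the flavan-4-yl cation (an O-alkylated ortho-quinone methide of ring A) is captured by C8 of ring A of the epigallocatechin unit of 17. The closest known reaction types are the acid-mediated cyclisation of 3-aryloxypropanal acetals to 4-alkoxychromans and the TMSOTf-mediated condensation of 4-alkoxyflavans with flavan-3-ol nucleophiles, here run in tandem. C2 and C3 are not touched, and the new C4 centre is controlled by the pseudoaxial 3-galloyloxy group of the 2,3-cis cation (direct shielding or a bridged acyloxonium ion), which forces attack on the opposite face and should give the 3,4-trans, 4β bond. The closure needs attack by ring A in preference to the much less nucleophilic ring B (which could only form an indane), and this is secured by the three oxygen substituents that activate the two equivalent ortho carbons of ring A. The coupling needs C8 over C6 of 17 and survival of its interflavan bond, which the higher nucleophilicity and accessibility of C8 of the upper unit of benzylated dimers, the excess of 17, the low temperature and the substoichiometric acid are meant to secure. Should 17 intercept the acyclic oxocarbenium ion first, ionisation of the resulting benzylic ether and the same ring closure lead to the same product.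

Step 13
Reactants: 19 docosa-O-benzyl trimer
Product: 20 (−)-epicatechin 3-O-gallate-(4β→8)-(−)-epigallocatechin 3-O-gallate-(4β→8)-(+)-catechin 3-O-gallate (CNP0321910.1)
Conditions: H2 (1 atm), 20% Pd(OH)2/C, THF/MeOH/H2O, rt
Reagents that add atoms: none
Why: Hydrogenolysis of all twenty-two benzyl ethers under neutral conditions should leave the three gallate esters, both interflavan bonds and all stereocentres untouched.

Compound list

1 | 4-bromo-1,2-bis(benzyloxy)benzene | Brc1ccc(OCc2ccccc2)c(OCc2ccccc2)c1 | starting material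
2 | 3,3-diethoxyprop-1-yne | C#CC(OCC)OCC | starting material
3 | 1,2-bis(benzyloxy)-4-(3,3-diethoxyprop-1-yn-1-yl)benzene | CCOC(OCC)C#Cc1ccc(OCc2ccccc2)c(OCc2ccccc2)c1 | intermediate
4 | 1,2-bis(benzyloxy)-4-[(Z)-3,3-diethoxyprop-1-en-1-yl]benzene | CCOC(OCC)/C=C\c1ccc(OCc2ccccc2)c(OCc2ccccc2)c1 | intermediate
5 | (2S,3S)-2-[3,4-bis(benzyloxy)phenyl]-3-(diethoxymethyl)oxirane | O1[C@@H](c2ccc(OCc3ccccc3)c(OCc3ccccc3)c2)[C@H]1C(OCC)OCC | intermediate
6 | 3,5-bis(benzyloxy)phenol | Oc1cc(OCc2ccccc2)cc(OCc2ccccc2)c1 | starting material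
7 | (1R,2S)-1-[3,4-bis(benzyloxy)phenyl]-1-[3,5-bis(benzyloxy)phenoxy]-3,3-diethoxypropan-2-ol | CCOC(OCC)[C@@H](O)[C@H](Oc1cc(OCc2ccccc2)cc(OCc2ccccc2)c1)c1ccc(OCc2ccccc2)c(OCc2ccccc2)c1 | intermediate
8 | 3,4,5-tris(benzyloxy)benzoic acid | OC(=O)c1cc(OCc2ccccc2)c(OCc2ccccc2)c(OCc2ccccc2)c1 | starting material
9 | (1R,2S)-1-[3,4-bis(benzyloxy)phenyl]-1-[3,5-bis(benzyloxy)phenoxy]-3,3-diethoxypropan-2-yl 3,4,5-tris(benzyloxy)benzoate | CCOC(OCC)[C@@H](OC(=O)c1cc(OCc2ccccc2)c(OCc2ccccc2)c(OCc2ccccc2)c1)[C@H](Oc1cc(OCc2ccccc2)cc(OCc2ccccc2)c1)c1ccc(OCc2ccccc2)c(OCc2ccccc2)c1 | intermediate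
10 | (+)-catechin, (2R,3S) | Oc1cc(O)c2c(c1)O[C@H](c1ccc(O)c(O)c1)[C@@H](O)C2 | starting material
11 | 5,7,3',4'-tetra-O-benzyl-(+)-catechin | c1c(OCc9ccccc9)cc(OCc9ccccc9)c2c1O[C@H](c1ccc(OCc9ccccc9)c(OCc9ccccc9)c1)[C@@H](O)C2 | intermediate
12 | 5,7,3',4'-tetra-O-benzyl-(+)-catechin 3-O-[3,4,5-tris(benzyloxy)benzoate] | c1c(OCc9ccccc9)cc(OCc9ccccc9)c2c1O[C@H](c1ccc(OCc9ccccc9)c(OCc9ccccc9)c1)[C@@H](OC(=O)c1cc(OCc9ccccc9)c(OCc9ccccc9)c(OCc9ccccc9)c1)C2 | intermediate
13 | (−)-epigallocatechin, (2R,3R) | O[C@@H]1Cc2c(O)cc(O)cc2O[C@@H]1c1cc(O)c(O)c(O)c1 | starting material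
14 | 5,7,3',4',5'-penta-O-benzyl-(−)-epigallocatechin, (2R,3R) | O[C@@H]1Cc2c(OCc9ccccc9)cc(OCc9ccccc9)cc2O[C@@H]1c1cc(OCc9ccccc9)c(OCc9ccccc9)c(OCc9ccccc9)c1 | intermediate
15 | octa-O-benzyl-(−)-epigallocatechin 3-O-gallate | O=C(O[C@@H]1Cc2c(OCc9ccccc9)cc(OCc9ccccc9)cc2O[C@@H]1c1cc(OCc9ccccc9)c(OCc9ccccc9)c(OCc9ccccc9)c1)c1cc(OCc9ccccc9)c(OCc9ccccc9)c(OCc9ccccc9)c1 | intermediate
16 | (2R,3R,4S)-5,7-bis(benzyloxy)-4-(2-ethoxyethoxy)-2-[3,4,5-tris(benzyloxy)phenyl]chroman-3-yl 3,4,5-tris(benzyloxy)benzoate | O=C(O[C@@H]1[C@@H](OCCOCC)c2c(OCc9ccccc9)cc(OCc9ccccc9)cc2O[C@@H]1c1cc(OCc9ccccc9)c(OCc9ccccc9)c(OCc9ccccc9)c1)c1cc(OCc9ccccc9)c(OCc9ccccc9)c(OCc9ccccc9)c1 | intermediate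
17 | pentadeca-O-benzyl ether of (−)-epigallocatechin 3-O-gallate-(4β→8)-(+)-catechin 3-O-gallate | O=C(O[C@@H]1[C@@H](c2c(OCc9ccccc9)cc(OCc9ccccc9)c3c2O[C@H](c2ccc(OCc9ccccc9)c(OCc9ccccc9)c2)[C@@H](OC(=O)c2cc(OCc9ccccc9)c(OCc9ccccc9)c(OCc9ccccc9)c2)C3)c2c(OCc9ccccc9)cc(OCc9ccccc9)cc2O[C@@H]1c1cc(OCc9ccccc9)c(OCc9ccccc9)c(OCc9ccccc9)c1)c1cc(OCc9ccccc9)c(OCc9ccccc9)c(OCc9ccccc9)c1 | intermediate
18 | (2R,3R)-5,7-bis(benzyloxy)-2-[3,4-bis(benzyloxy)phenyl]-4-ethoxychroman-3-yl 3,4,5-tris(benzyloxy)benzoate, mixture of C4 epimers, not isolated | CCOC1c2c(OCc9ccccc9)cc(OCc9ccccc9)cc2O[C@H](c2ccc(OCc9ccccc9)c(OCc9ccccc9)c2)[C@@H]1OC(=O)c1cc(OCc9ccccc9)c(OCc9ccccc9)c(OCc9ccccc9)c1 | intermediate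
19 | docosa-O-benzyl ether of (−)-epicatechin 3-O-gallate-(4β→8)-(−)-epigallocatechin 3-O-gallate-(4β→8)-(+)-catechin 3-O-gallate | O=C(O[C@@H]1[C@@H](c2c(OCc9ccccc9)cc(OCc9ccccc9)c3c2O[C@H](c2ccc(OCc9ccccc9)c(OCc9ccccc9)c2)[C@@H](OC(=O)c2cc(OCc9ccccc9)c(OCc9ccccc9)c(OCc9ccccc9)c2)C3)c2c(OCc9ccccc9)cc(OCc9ccccc9)c([C@H]3c4c(OCc9ccccc9)cc(OCc9ccccc9)cc4O[C@H](c4ccc(OCc9ccccc9)c(OCc9ccccc9)c4)[C@@H]3OC(=O)c3cc(OCc9ccccc9)c(OCc9ccccc9)c(OCc9ccccc9)c3)c2O[C@@H]1c1cc(OCc9ccccc9)c(OCc9ccccc9)c(OCc9ccccc9)c1)c1cc(OCc9ccccc9)c(OCc9ccccc9)c(OCc9ccccc9)c1 | intermediate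
20 | (−)-epicatechin 3-O-gallate-(4β→8)-(−)-epigallocatechin 3-O-gallate-(4β→8)-(+)-catechin 3-O-gallate (CNP0321910.1) | O=C(O[C@@H]1[C@@H](c2c(O)cc(O)c3c2O[C@H](c2ccc(O)c(O)c2)[C@@H](OC(=O)c2cc(O)c(O)c(O)c2)C3)c2c(O)cc(O)c([C@H]3c4c(O)cc(O)cc4O[C@H](c4ccc(O)c(O)c4)[C@@H]3OC(=O)c3cc(O)c(O)c(O)c3)c2O[C@@H]1c1cc(O)c(O)c(O)c1)c1cc(O)c(O)c(O)c1 | target

Total step count: 13. Longest linear sequence: 7 steps (steps 1, 2, 3, 4, 5, 12, 13).

Steps most likely to fail

Step 12. The acid strength needed to ionise the α-acyloxy acetal of 9 may also ionise the existing interflavan bond of 17 and scramble it, and the C4 cation, for which 17 cannot be offered in large excess, may be lost to self-condensation or to attack at C6. The fallback sets out from 9 and comes back at 19; it separates ring closure from interflavan bond formation and moves the coupling from Lewis-acid to thiophile activation. 9 alone is cyclised with BF3·OEt2 in CH2Cl2 containing an excess of ethanol at 0 °C, so that ring C still closes in this operation while the alcohol returns the cation to 18. Benzyl mercaptan is then added at −20 °C and replaces the 4-ethoxy group to give the bench-stable (2R,3S,4S)-4-(benzylsulfanyl)-5,7-bis(benzyloxy)-2-[3,4-bis(benzyloxy)phenyl]chroman-3-yl 3,4,5-tris(benzyloxy)benzoate F1, which is isolated. F1 and 17 are then joined with AgBF4 in THF at 0 °C, the silver ion removing the thiolate under nearly neutral conditions, to give 19.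

Step 4. Partial ionisation of the electron-rich benzylic C–O bond of 5 would erode the stereospecificity of the opening, and the ambident phenoxide may alkylate on carbon or open the epoxide at the other carbon. The fallback sets out from 1 and comes back at 9, replacing steps 1 to 5; the aryl ether is made by O-arylation of a carbinol whose configuration is already fixed, so no substitution at the stereocentre is needed. Bromine–lithium exchange of 1 (n-BuLi, THF, −78 °C) and quenching with DMF give 3,4-bis(benzyloxy)benzaldehyde F2. Brown alkoxyallylboration of F2 with the (Z)-γ-(methoxymethoxy)allylborane made from allyl methoxymethyl ether, sec-BuLi, (−)-Ipc2BOMe and BF3·OEt2 (−78 °C, NaOH/H2O2 work-up) should give, under reagent control, the syn adduct (1R,2R)-1-[3,4-bis(benzyloxy)phenyl]-2-(methoxymethoxy)but-3-en-1-ol F3. Buchwald–Hartwig C–O coupling with 1-bromo-3,5-bis(benzyloxy)benzene ([Pd(allyl)Cl]2, RockPhos, Cs2CO3, toluene, 90 °C) arylates the hydroxyl with retention to give 4-[(1R,2R)-1-[3,5-bis(benzyloxy)phenoxy]-2-(methoxymethoxy)but-3-en-1-yl]-1,2-bis(benzyloxy)benzene F4. Removal of the methoxymethyl group (TMSOTf, 2,2'-bipyridyl, CH2Cl2, 0 °C, then water) gives (1R,2R)-1-[3,4-bis(benzyloxy)phenyl]-1-[3,5-bis(benzyloxy)phenoxy]but-3-en-2-ol F5. Steglich esterification with 8 (DCC, DMAP) gives (1R,2R)-1-[3,4-bis(benzyloxy)phenyl]-1-[3,5-bis(benzyloxy)phenoxy]but-3-en-2-yl 3,4,5-tris(benzyloxy)benzoate F6. Lemieux–Johnson cleavage (OsO4 cat., NaIO4, 2,6-lutidine, dioxane/water) gives (1R,2S)-1-[3,4-bis(benzyloxy)phenyl]-1-[3,5-bis(benzyloxy)phenoxy]-3-oxopropan-2-yl 3,4,5-tris(benzyloxy)benzoate F7. Acetalisation (HC(OEt)3, EtOH, pyridinium tosylate) returns 9.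

Step 10. Hydride abstraction at C4 may be slow next to the electron-withdrawing 3-galloyloxy group, so that oxidation of benzyl ethers or over-oxidation at C4 competes. The fallback sets out from 14 and comes back at 16; the oxidation is done on the free 3-ol, before the ester is put on. DDQ and 2-ethoxyethanol in CH2Cl2 convert 14 into (2R,3R,4S)-5,7-bis(benzyloxy)-4-(2-ethoxyethoxy)-2-[3,4,5-tris(benzyloxy)phenyl]chroman-3-ol F8. Steglich esterification of F8 with 8 (DCC, DMAP, CH2Cl2) gives 16.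

Further compounds

F1 | step 12 | (2R,3S,4S)-4-(benzylsulfanyl)-5,7-bis(benzyloxy)-2-[3,4-bis(benzyloxy)phenyl]chroman-3-yl 3,4,5-tris(benzyloxy)benzoate | c1ccccc1CS[C@H]1c2c(OCc9ccccc9)cc(OCc9ccccc9)cc2O[C@H](c2ccc(OCc9ccccc9)c(OCc9ccccc9)c2)[C@@H]1OC(=O)c1cc(OCc9ccccc9)c(OCc9ccccc9)c(OCc9ccccc9)c1
F2 | step 4 | 3,4-bis(benzyloxy)benzaldehyde | O=Cc1ccc(OCc2ccccc2)c(OCc2ccccc2)c1
F3 | step 4 | (1R,2R)-1-[3,4-bis(benzyloxy)phenyl]-2-(methoxymethoxy)but-3-en-1-ol | O[C@H](c1ccc(OCc2ccccc2)c(OCc2ccccc2)c1)[C@@H](C=C)OCOC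
F4 | step 4 | 4-[(1R,2R)-1-[3,5-bis(benzyloxy)phenoxy]-2-(methoxymethoxy)but-3-en-1-yl]-1,2-bis(benzyloxy)benzene | O([C@H](c1ccc(OCc2ccccc2)c(OCc2ccccc2)c1)[C@@H](C=C)OCOC)c1cc(OCc2ccccc2)cc(OCc2ccccc2)c1
F5 | step 4 | (1R,2R)-1-[3,4-bis(benzyloxy)phenyl]-1-[3,5-bis(benzyloxy)phenoxy]but-3-en-2-ol | O([C@H](c1ccc(OCc2ccccc2)c(OCc2ccccc2)c1)[C@@H](C=C)O)c1cc(OCc2ccccc2)cc(OCc2ccccc2)c1
F6 | step 4 | (1R,2R)-1-[3,4-bis(benzyloxy)phenyl]-1-[3,5-bis(benzyloxy)phenoxy]but-3-en-2-yl 3,4,5-tris(benzyloxy)benzoate | O([C@H](c1ccc(OCc2ccccc2)c(OCc2ccccc2)c1)[C@@H](C=C)OC(=O)c1cc(OCc2ccccc2)c(OCc2ccccc2)c(OCc2ccccc2)c1)c1cc(OCc2ccccc2)cc(OCc2ccccc2)c1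
F7 | step 4 | (1R,2S)-1-[3,4-bis(benzyloxy)phenyl]-1-[3,5-bis(benzyloxy)phenoxy]-3-oxopropan-2-yl 3,4,5-tris(benzyloxy)benzoate | O([C@H](c1ccc(OCc2ccccc2)c(OCc2ccccc2)c1)[C@@H](C=O)OC(=O)c1cc(OCc2ccccc2)c(OCc2ccccc2)c(OCc2ccccc2)c1)c1cc(OCc2ccccc2)cc(OCc2ccccc2)c1
F8 | step 10 | (2R,3R,4S)-5,7-bis(benzyloxy)-4-(2-ethoxyethoxy)-2-[3,4,5-tris(benzyloxy)phenyl]chroman-3-ol | O[C@@H]1[C@@H](OCCOCC)c2c(OCc9ccccc9)cc(OCc9ccccc9)cc2O[C@@H]1c1cc(OCc9ccccc9)c(OCc9ccccc9)c(OCc9ccccc9)c1
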